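Readings and results were generated by integration with constants of no real substance; scatter was added.

**The pitfall.** A log plot of one run bends, and I was tempted to read that bend as an order above one in substrate. The comparison that counts is between charges.

all flasks: free catalyst 2.40 mM

| run | substrate | time |
|---|---|---|
| midnight | 120 mM |  |
| summer | 72.0 mM |  |
| dawn | 180 mM |  |
| autumn | 290 mM | 30 min |

- midnight run (time / min: [substrate] / mM): 4.3: 83.3; 8.6: 59.3; 13: 42.7; 17: 31.3; 21: 24.4; 26: 17.1; 30: 13.8
- summer run (time / min: [substrate] / mM): 4.3: 49.9; 8.6: 35.3; 13: 26.1; 17: 19.5; 21: 15.0; 26: 11.1; 30: 9.0
- dawn run (time / min: [substrate] / mM): 4.3: 124.3; 8.6: 88.9; 13: 62.7; 17: 47.5; 21: 36.0; 26: 27.1; 30: 21.5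

(scatter of a reading: 0.4 mM)

- reaction order in [substrate] at the outset, round the charge of the midnight run, defined at two percent of the substrate turned into product (one fixed amount of product, the same in the runs compared)
- substrate in the autumn run at 30 min, as a share of the substrate charged
- which of these the readings show (the substrate ties up the catalyst / the product decays / the catalyst dies in pairs / nothing beyond the main steps / the catalyst wakes slowly)

- Overall: substrate -> product, with free catalyst as catalyst.
- Constant volume, constant temperature.
- An order is taken over about fifteen percent of the charge, up and down.

**Across charges.** Over the first 4.3 min the dawn run lost 55.7 mM of substrate and the summer run 22.1 mM, so these two charges gave me an order of 1.01. This was a hand figure, taken over a wider span than the one asked.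

**The correction.** With first order, one quantity serves the three charges: θ, the natural logarithm of substrate charged over substrate left. Pooled, θ ran at 0.0856 /min up to the first reading, a pseudo-first-order constant averaged over that span. Held for 30 min, that pace gives 2.57. The midnight run read 2.16 at that time, a shortfall of 0.410, so I took the pace to have sagged with time as catalyst was lost.

**The weak link.** That figure hung on one reading of 13.8 mM, with a scatter of 0.4 mM. I reforged it from the sums of the three runs, which gave 2.13, my clock: the pooled θ at 30 min. The autumn run, charged with 290 mM, more than the 180 mM of the dawn run, should then keep 11.9 %, about 34.5 mM, provided first order holds beyond the charges tried.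

**The forecast.** It gave order 1, 11.9 % and "the catalyst dies in pairs", on this ground, said of the apparent rate constant: “It falls with time rather than with concentration, and identically in every run”.

**The flask.** It gave order 1.0, 11.5 % and "the catalyst dies in pairs".

    free catalyst + substrate → product + free catalyst (36.84 /M/min)
    2 free catalyst → 2 spent catalyst (3.342 /M/min)

In the summer run θ reached 0.693 at 8.35 min, so a third of my clock reading had passed in 27.8 % of the time. In the autumn run free catalyst turned substrate into product for the full 30 min while it fell in pairs to spent catalyst, from 2.40 mM to 1.62 mM, and θ ended at 2.16, with 33.3 mM of substrate left.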